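Target in the dusk run rises fast and then stalls: 0.225 M at 4.0 min, 0.270 M at 8.0 min. That last reading is a third of the starting material charged. The summer run has the dusk charge with target already added, and two chemists dispute what that added target does.

| setting | dusk | autumn | spring | dawn | summer |
|---|---|---|---|---|---|
| starting material | 0.800 M | 0.480 M | 1.60 M | 0.800 M | 0.800 M |
| coupling partner | 0.880 M | 0.560 M | 0.880 M | 0.880 M | 0.880 M |
| catalyst | 0.0240 M | 0.0240 M | 0.0240 M | 0.0480 M | 0.0240 M |
| target |  |  |  |  | 0.240 M |
| time |  |  |  |  | 8.0 min |

- dusk run (time / min: [target] / M): 1.3: 0.131; 2.7: 0.195; 4.0: 0.225; 5.3: 0.237; 6.7: 0.247; 8.0: 0.270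
- autumn run (time / min: [target] / M): 1.3: 0.065; 2.7: 0.125; 4.0: 0.158; 5.3: 0.169; 6.7: 0.160; 8.0: 0.175
- spring run (time / min: [target] / M): 1.3: 0.145; 2.7: 0.229; 4.0: 0.268; 5.3: 0.303; 6.7: 0.327; 8.0: 0.334
- dawn run (time / min: [target] / M): 1.3: 0.229; 2.7: 0.323; 4.0: 0.348; 5.3: 0.369; 6.7: 0.373; 8.0: 0.383

(each reading ± 0.008 M)

1. apparent order in [catalyst] of the starting rate, round the charge of the dusk run (the rate where two percent of its starting material have turned into target)
2. apparent order in [starting material] of the starting rate, round the charge of the dusk run (the rate where two percent of its starting material have turned into target) (one fixed amount of target, the same in the runs compared)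
3. target in the summer run at 8.0 min, as a share of the starting material charged

- Overall: starting material + coupling partner -> target, with catalyst as catalyst.
- Constant volume, constant temperature.
- Readings of a species count what is bound in complexes too.
- "The second partner" is coupling partner.
- An order is taken over about fifteen percent of the charge, up and down.
- A share of target counts the target that was charged too.

The first chemist holds that charged target is a spectator. To her the stall is a matter of the clock. So the summer run makes what the dusk run made in 8.0 min and keeps its charge on top. That gives 0.510 M, or 63.7% of the starting material.

The second chemist holds that the slowing follows [target], not the clock. His evidence is the dawn run. Its reading at 1.3 min is 1.75 times the dusk reading at that time. Yet its reading at 8.0 min is 1.42 times the dusk reading, a lower ratio than the early one.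

So he freezes one number. The dusk run passes the summer charge near 5.3 min, where it reads 0.237 M. He takes the creep rate, the net slope of target across the dusk readings from there to 8.0 min, 0.0122 M min⁻¹. The scatter puts 0.00419 M min⁻¹ on that reading. Held for 8.0 min on top of the charge, it gives 0.338 M, or 42.2%.

The forecast takes his side by another road, a “product-driven catalyst death”. It gives order 1 in catalyst, order 0.15 in starting material, and 41% for the summer run. His creep reckoning lands near that share but is not the same number.

The simulation gives order 1.0 in catalyst, order 0.34 in starting material, and 40.7% for the summer run. The forecast's order in starting material is lower than that.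

    catalyst + starting material ⇌ catalyst-substrate complex, settled at all times (5.300 L mol⁻¹)
    catalyst-substrate complex + coupling partner → target + catalyst + by-product (14.88 L mol⁻¹ min⁻¹)
    target + coupling partner → side product (0.3696 L mol⁻¹ min⁻¹)
    2 starting material ⇌ idle substrate dimer, settled at all times (15.30 L mol⁻¹)

The summer run crept at 0.0107 M min⁻¹, against the 0.0122 M min⁻¹ read from the dusk run. Its share stays at 40.7% because target reacts with coupling partner to side product. In the summer run computed without that step, the share reaches 99.7% and the creep is 0.0697 M min⁻¹. The spectator view has its region at the two-percent mark: the loss of target is not the reason for the order in starting material there, which is 0.34 with the loss and 0.32 without it.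

(The data were computed with constants of no real substance.)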